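**Plan**

1. Retrosynthesis: remove the seven benzyl ethers, then cut C3–C4 and C2–H in ring C of the upper flavanone; re-joining C4 to C2 contracts that ring to a 2,2-disubstituted benzofuran-3(2H)-one (13) with C3 as an exocyclic CH(NHTs) carbon.
2. Further cuts: C2–C3 (Mannich) gives 2-arylbenzofuranone 4 and the N-tosyl imine 12 of the lower flavanone; 4 is cut at C2–aryl; 12 at C8''–CHO, at C2''–aryl and back to a chromone.
3. Forward: the lower unit's pyranone ring is closed first (chromone, then flavanone), C8'' is functionalised, the two halves are joined on the five-membered ring, and ring C of the upper unit arises last by a five-to-six ring expansion.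
4. Enabling feature: C4 (ketone carbon), C2 (bonded to O1 and the catechol ring) and C3 (bonded to C8'', which lies between two ring oxygens and para to a third) are contiguous. A cation at C3 is stabilised by that trioxygenated ring, the acyl carbon C4 can shift to it from C2, and the charge then rests on C2 between O1 and the catechol ring.
5. Stereochemistry: C2'' from a ligand-controlled Pd conjugate addition; the quaternary C2 of 13 from a squaramide-catalysed Mannich addition; C3 by 1,2-transfer of chirality during the acyl shift; C2 by hydride delivery anti to the 3-aryl group, which gives the 2,3-cis arrangement.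

Key step: step 9

Remark: the given (2R,3R) configuration places the two aryl groups of the upper ring cis, the less stable arrangement next to the ketone, so C3 is created in the last C–C bond-forming step without base and only neutral hydrogenolysis follows; the facial sense of the catalyst in step 4 is assumed as written and would be corrected with the antipodal ligand, while in step 8 one calibration run settles the choice of catalyst.

**Route**

Step 1
Reactants: 1 4,6-dihydroxybenzofuran-3(2H)-one
Product: 2 4,6-bis(benzyloxy)benzofuran-3(2H)-one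
Conditions: BnBr (2.2 equiv), K2CO3 (2.2 equiv), DMF, 0 °C to rt
Reagents that add atoms: benzyl bromide, BrCc1ccccc1
Why: Williamson O-benzylation of the two phenols should proceed at oxygen because the phenoxides are far more readily formed than the ketone enolate; no stereocenter is formed.

Step 2
Reactants: 2 4,6-bis(benzyloxy)benzofuran-3(2H)-one; 3 4-bromo-1,2-bis(benzyloxy)benzene
Product: 4 rac-4,6-bis(benzyloxy)-2-[3,4-bis(benzyloxy)phenyl]benzofuran-3(2H)-one
Conditions: Pd(OAc)2 (3 mol%), XPhos (6 mol%), NaOC(CH3)3 (2.2 equiv), toluene, 80 °C, argon; aq. NH4Cl work-up under argon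
Reagents that add atoms: none
Why: Palladium-catalysed ketone α-arylation should stop after one aryl transfer because the product is held as its stabilised, hindered enolate; the new C2 centre is configurationally labile and is left racemic on purpose.

Step 3
Reactants: 5 1-[2,4-bis(benzyloxy)-6-hydroxyphenyl]ethanone
Product: 7 5,7-bis(benzyloxy)-4H-chromen-4-one, via enaminone 6 (not isolated)
Conditions: Me2NCH(OMe)2, toluene, 100 °C; then glacial AcOH, 80 °C
Reagents that add atoms: N,N-dimethylformamide dimethyl acetal, COC(OC)N(C)C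
Why: Enaminone formation at the acetyl group followed by acid-promoted addition–elimination of the phenol (loss of dimethylamine) is the standard chromone synthesis from 2-hydroxyacetophenones; no stereocenter is formed.

Step 4
Reactants: 7 5,7-bis(benzyloxy)-4H-chromen-4-one; 8 4-(benzyloxy)phenylboronic acid
Product: 9 (2S)-5,7-bis(benzyloxy)-2-[4-(benzyloxy)phenyl]chroman-4-one
Conditions: Pd(OCOCF3)2 (5 mol%), (R)-4-tert-butyl-2-(pyridin-2-yl)-4,5-dihydrooxazole (6 mol%), NH4PF6 (30 mol%), H2O (5 equiv), ClCH2CH2Cl, 60 °C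
Reagents that add atoms: none
Why: Palladium-catalysed asymmetric conjugate addition of an arylboronic acid to a chromone (1,4-addition of the Hayashi–Miyaura type) should set C2'' as S through ligand-controlled enantioface selection in the aryl insertion, under base-free conditions that do not open the flavanone.

Step 5
Reactants: 9 (2S)-5,7-bis(benzyloxy)-2-[4-(benzyloxy)phenyl]chroman-4-one
Product: 10 (2S)-5,7-bis(benzyloxy)-2-[4-(benzyloxy)phenyl]-8-iodochroman-4-one
Conditions: N-iodosuccinimide (1.05 equiv), CF3CO2H (10 mol%), MeCN–CH2Cl2, 0 °C to rt, dark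
Reagents that add atoms: N-iodosuccinimide, O=C1CCC(=O)N1I
Why: Electrophilic aromatic iodination should go to C8, the activated position flanked by only one benzyloxy group (C6 lies between two), and the mild acid leaves C2'' untouched.

Step 6
Reactants: 10 (2S)-5,7-bis(benzyloxy)-2-[4-(benzyloxy)phenyl]-8-iodochroman-4-one
Product: 11 (2S)-5,7-bis(benzyloxy)-2-[4-(benzyloxy)phenyl]-4-oxochroman-8-carbaldehyde
Conditions: CO (1 atm), Bu3SnH (1.1 equiv, syringe pump), Pd(PPh3)4 (5 mol%), toluene, 50 °C
Reagents that add atoms: carbon monoxide, [C-]#[O+]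
Why: Stille-type reductive carbonylation (oxidative addition, CO insertion, hydride transfer from tin) converts the aryl iodide into the aldehyde under neutral conditions that cannot epimerise C2''.

Step 7
Reactants: 11 (2S)-5,7-bis(benzyloxy)-2-[4-(benzyloxy)phenyl]-4-oxochroman-8-carbaldehyde
Product: 12 N-[(E)-{(2S)-5,7-bis(benzyloxy)-2-[4-(benzyloxy)phenyl]-4-oxochroman-8-yl}methylidene]-4-methylbenzenesulfonamide
Conditions: TsNH2 (1.2 equiv), Ti(OEt)4 (3 equiv), toluene, 80 °C
Reagents that add atoms: 4-methylbenzenesulfonamide, Cc1ccc(cc1)S(N)(=O)=O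
Why: Titanium-alkoxide-mediated condensation should convert the hindered aldehyde (far more reactive than the diaryl-type ketone) into the N-sulfonyl aldimine; no stereocenter is formed.

Step 8
Reactants: 4 rac-4,6-bis(benzyloxy)-2-[3,4-bis(benzyloxy)phenyl]benzofuran-3(2H)-one; 12 N-[(E)-{(2S)-5,7-bis(benzyloxy)-2-[4-(benzyloxy)phenyl]-4-oxochroman-8-yl}methylidene]-4-methylbenzenesulfonamide
Product: 13 (2S)-4,6-bis(benzyloxy)-2-[3,4-bis(benzyloxy)phenyl]-2-[{(2S)-5,7-bis(benzyloxy)-2-[4-(benzyloxy)phenyl]-4-oxochroman-8-yl}(tosylamino)methyl]benzofuran-3(2H)-one (either epimer at the NHTs carbon)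
Conditions: quinine- or quinidine-derived (9-epi series) squaramide 3-{[3,5-bis(trifluoromethyl)phenyl]amino}-4-[(6'-methoxycinchonan-9-yl)amino]cyclobut-3-ene-1,2-dione (10 mol%, the pseudoenantiomer that leads to S at the quaternary C2), toluene, −20 °C to rt, argon
Reagents that add atoms: none
Why: Organocatalytic asymmetric Mannich addition: the quinuclidine deprotonates the acidic, rapidly racemising 2-aryl ketone (both enantiomers of 4 give the same enolate) while the squaramide binds the sulfonyl imine, so the catalyst selects the enolate face and sets the quaternary C2 as S; the configuration at the NHTs carbon is immaterial.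

Step 9
Reactants: 13 (2S)-4,6-bis(benzyloxy)-2-[3,4-bis(benzyloxy)phenyl]-2-[{(2S)-5,7-bis(benzyloxy)-2-[4-(benzyloxy)phenyl]-4-oxochroman-8-yl}(tosylamino)methyl]benzofuran-3(2H)-one
Product: 16 (2R,3R)-5,7-bis(benzyloxy)-2-[3,4-bis(benzyloxy)phenyl]-3-{(2S)-5,7-bis(benzyloxy)-2-[4-(benzyloxy)phenyl]-4-oxochroman-8-yl}chroman-4-one, via benzylic cation 14 (not isolated), via oxocarbenium ion 15 (not isolated)
Conditions: HN(SO2CF3)2 (10 mol%), Et3SiH (3 equiv, added slowly), CH2Cl2, −60 to −20 °C
Reagents that add atoms: none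
Why: Proposed new method: the acid ionises the C–N bond of 13 (the sulfonamide leaves from the benzylic carbon activated by two ortho and one para oxygen of ring A of the lower unit) to cation 14, the acyl carbon C4 shifts from C2 to that carbon, breaking C2–C4 of the five-membered ring and forming C3–C4, and the resulting six-membered oxocarbenium ion 15 (charge at C2 held by O1 and the catechol ring) is reduced at C2 by Et3SiH. The closest known reaction types are the Lewis-acid rearrangement of α,β-epoxy ketones to 1,3-dicarbonyl compounds by 1,2-acyl migration to a benzylic cation, semipinacol and Tiffeneau–Demjanov ring expansions, and the silane reduction of cyclic oxocarbenium ions. The pyranone ring is not closed by joining two chain ends but by a suprafacial 1,2-shift that enlarges the benzofuranone ring from five to six members, so no Baldwin constraint applies. C3 is controlled by the quaternary C2 of 13: both epimers at the NHTs carbon give the same planar cation, and the shift should pass through the rotamer that holds the bulky lower-unit aryl group anti to the catechol ring and next to the small O1, which for (S)-C2 delivers C4 to the face that gives 3R. C2 is then controlled by C3: the 3-aryl group sits pseudo-axial (A(1,2) strain with the in-plane 2-aryl group) and the hydride enters anti to it, which places the two aryl groups cis (2R). The step needs acyl migration to win over migration of the catechol ring or of O1 (only the acyl shift leaves a cation stabilised by both O1 and an aryl group), over reduction of 14 before it rearranges (14 is the more stabilised and less electrophilic ion, and the silane is kept dilute and cold), and over loss of H3 from 15 to the flavone (the C3–H bond lies near the nodal plane of the cation and no base is present).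

Step 10
Reactants: 16 (2R,3R)-5,7-bis(benzyloxy)-2-[3,4-bis(benzyloxy)phenyl]-3-{(2S)-5,7-bis(benzyloxy)-2-[4-(benzyloxy)phenyl]-4-oxochroman-8-yl}chroman-4-one
Product: 17 (2R,3R)-2-(3,4-dihydroxyphenyl)-5,7-dihydroxy-3-[(2S)-5,7-dihydroxy-2-(4-hydroxyphenyl)-4-oxochroman-8-yl]chroman-4-one
Conditions: H2 (1 atm), Pd/C (10 wt%), EtOAc–MeOH, rt
Reagents that add atoms: none
Why: Hydrogenolysis of the seven benzyl ethers is neutral, so neither the enolisable cis-C3 centre nor the two flavanone C2 centres (sensitive to base through ring opening) should be disturbed.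

**Compound list**

1 | 4,6-dihydroxybenzofuran-3(2H)-one | O=C1COc2cc(O)cc(O)c21 | starting material
2 | 4,6-bis(benzyloxy)benzofuran-3(2H)-one | O=C1COc2cc(OCc3ccccc3)cc(OCc3ccccc3)c21 | intermediate
3 | 4-bromo-1,2-bis(benzyloxy)benzene | Brc1ccc(OCc2ccccc2)c(OCc2ccccc2)c1 | starting material
4 | rac-4,6-bis(benzyloxy)-2-[3,4-bis(benzyloxy)phenyl]benzofuran-3(2H)-one | O=C1C(c2ccc(OCc3ccccc3)c(OCc3ccccc3)c2)Oc2cc(OCc3ccccc3)cc(OCc3ccccc3)c21 | intermediate
5 | 1-[2,4-bis(benzyloxy)-6-hydroxyphenyl]ethanone | CC(=O)c1c(O)cc(OCc2ccccc2)cc1OCc1ccccc1 | starting material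
6 | (E)-1-[2,4-bis(benzyloxy)-6-hydroxyphenyl]-3-(dimethylamino)prop-2-en-1-one | CN(C)/C=C/C(=O)c1c(O)cc(OCc2ccccc2)cc1OCc1ccccc1 | intermediate (not isolated)
7 | 5,7-bis(benzyloxy)-4H-chromen-4-one | O=c1ccoc2cc(OCc3ccccc3)cc(OCc3ccccc3)c12 | intermediate
8 | 4-(benzyloxy)phenylboronic acid | OB(O)c1ccc(OCc2ccccc2)cc1 | starting material
9 | (2S)-5,7-bis(benzyloxy)-2-[4-(benzyloxy)phenyl]chroman-4-one | O=C1C[C@@H](c2ccc(OCc3ccccc3)cc2)Oc2cc(OCc3ccccc3)cc(OCc3ccccc3)c21 | intermediate
10 | (2S)-5,7-bis(benzyloxy)-2-[4-(benzyloxy)phenyl]-8-iodochroman-4-one | O=C1C[C@@H](c2ccc(OCc3ccccc3)cc2)Oc2c(I)c(OCc3ccccc3)cc(OCc3ccccc3)c21 | intermediate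
11 | (2S)-5,7-bis(benzyloxy)-2-[4-(benzyloxy)phenyl]-4-oxochroman-8-carbaldehyde | O=C1C[C@@H](c2ccc(OCc3ccccc3)cc2)Oc2c(C=O)c(OCc3ccccc3)cc(OCc3ccccc3)c21 | intermediate
12 | N-[(E)-{(2S)-5,7-bis(benzyloxy)-2-[4-(benzyloxy)phenyl]-4-oxochroman-8-yl}methylidene]-4-methylbenzenesulfonamide | O=C1C[C@@H](c2ccc(OCc3ccccc3)cc2)Oc2c(/C=N/S(=O)(=O)c3ccc(C)cc3)c(OCc3ccccc3)cc(OCc3ccccc3)c21 | intermediate
13 | (2S)-4,6-bis(benzyloxy)-2-[3,4-bis(benzyloxy)phenyl]-2-[{(2S)-5,7-bis(benzyloxy)-2-[4-(benzyloxy)phenyl]-4-oxochroman-8-yl}(tosylamino)methyl]benzofuran-3(2H)-one, either epimer at the NHTs carbon | O=C1C[C@@H](c2ccc(OCc3ccccc3)cc2)Oc2c1c(OCc1ccccc1)cc(OCc1ccccc1)c2C(NS(=O)(=O)c1ccc(C)cc1)[C@]1(c2ccc(OCc3ccccc3)c(OCc3ccccc3)c2)Oc2cc(OCc3ccccc3)cc(OCc3ccccc3)c2C1=O | intermediate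
14 | benzylic cation from 13 after loss of the sulfonamide, as its bis(triflyl)amide ion pair | O=C1C[C@@H](c2ccc(OCc3ccccc3)cc2)Oc2c1c(OCc1ccccc1)cc(OCc1ccccc1)c2[CH+][C@]1(c2ccc(OCc3ccccc3)c(OCc3ccccc3)c2)Oc2cc(OCc3ccccc3)cc(OCc3ccccc3)c2C1=O.FC(F)(F)S(=O)(=O)[N-]S(=O)(=O)C(F)(F)F | intermediate (not isolated)
15 | ring-expanded (3S)-4-oxochroman-2-ylium (oxocarbenium) ion, as its bis(triflyl)amide ion pair | O=C1C[C@@H](c2ccc(OCc3ccccc3)cc2)Oc2c1c(OCc1ccccc1)cc(OCc1ccccc1)c2[C@H]1C(=O)c2c(OCc3ccccc3)cc(OCc3ccccc3)cc2[O+]=C1c1ccc(OCc2ccccc2)c(OCc2ccccc2)c1.FC(F)(F)S(=O)(=O)[N-]S(=O)(=O)C(F)(F)F | intermediate (not isolated)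
16 | (2R,3R)-5,7-bis(benzyloxy)-2-[3,4-bis(benzyloxy)phenyl]-3-{(2S)-5,7-bis(benzyloxy)-2-[4-(benzyloxy)phenyl]-4-oxochroman-8-yl}chroman-4-one | O=C1C[C@@H](c2ccc(OCc3ccccc3)cc2)Oc2c1c(OCc1ccccc1)cc(OCc1ccccc1)c2[C@H]1C(=O)c2c(OCc3ccccc3)cc(OCc3ccccc3)cc2O[C@H]1c1ccc(OCc2ccccc2)c(OCc2ccccc2)c1 | intermediate
17 | (2R,3R)-2-(3,4-dihydroxyphenyl)-5,7-dihydroxy-3-[(2S)-5,7-dihydroxy-2-(4-hydroxyphenyl)-4-oxochroman-8-yl]chroman-4-one | O=C1C[C@@H](c2ccc(O)cc2)Oc2c1c(O)cc(O)c2[C@H]1C(=O)c2c(O)cc(O)cc2O[C@H]1c1ccc(O)c(O)c1 | target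

**Step count and risks**

Total steps: 10. Longest linear sequence: 8 (steps 3 to 10, from 5 to 17).

Steps most likely to fail:

1. Step 9 (Proposed new method). The first-formed cation may be reduced before the acyl group shifts, the catechol ring may migrate instead of the acyl group, the oxocarbenium ion may lose its C3 proton to give the flavone, or the rotamer preference may be too weak for clean transfer of chirality. The fallback uses known chemistry, sets out from 10 and returns at 17.
   - Miyaura borylation of 10 (bis(pinacolato)diboron, PdCl2(dppf), KOAc, dioxane, 80 °C) should give (2S)-5,7-bis(benzyloxy)-2-[4-(benzyloxy)phenyl]-8-(4,4,5,5-tetramethyl-1,3,2-dioxaborolan-2-yl)chroman-4-one F1.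
   - Separately, commercial luteolin F2 would be benzylated (BnBr, K2CO3, DMF) to 5,7,3',4'-tetrakis(benzyloxy)flavone F3 and iodinated at C3 (I2, (NH4)2Ce(NO3)6, MeCN) to 5,7-bis(benzyloxy)-2-[3,4-bis(benzyloxy)phenyl]-3-iodo-4H-chromen-4-one F4.
   - Suzuki–Miyaura coupling of F1 with F4 (Pd(OAc)2, SPhos, K3PO4, toluene–H2O, 70 °C) should give the 3-(flavanon-8-yl)flavone F5.
   - Hydrogenation of F5 (H2, 4 atm, Pd/C, EtOAc–MeOH) adds hydrogen to C2=C3 from one face (cis) and removes the benzyl groups. It should give 17 together with its (2S,3S,2''S) diastereomer F6; the two differ by the fixed 2''S centre and would be separated by reversed-phase chromatography.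

2. Step 8. Addition to the hindered, electron-rich imine may be slow or reversible, and facial control at the new quaternary carbon may be poor. The fallback gives up catalyst control in favour of separating diastereomers; it sets out from 4 and returns at 13.
   - 4 is converted with Me3SiCl and Et3N into {4,6-bis(benzyloxy)-2-[3,4-bis(benzyloxy)phenyl]benzofuran-3-yl}oxy(trimethyl)silane F7.
   - Mukaiyama–Mannich addition of F7 to 12 (BF3·OEt2, CH2Cl2, −78 °C) should give 13 and its (2R)-epimer at the quaternary carbon F8, which are diastereomers because of the 2''S centre and would be separated by chromatography.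

3. Step 5. The iodination may show poor site selectivity between C8, C6 and the benzyloxyphenyl ring. The fallback fixes the position by phenol-directed formylation before the pyranone ring exists; it sets out from 5 and returns at 11.
   - Magnesium-mediated ortho-formylation of 5 (MgCl2, Et3N, paraformaldehyde, MeCN, reflux; Casnati–Skattebøl conditions) can only reach the free position next to the phenol and should give 3-acetyl-4,6-bis(benzyloxy)-2-hydroxybenzaldehyde F9.
   - Chromone formation as in step 3 should give 5,7-bis(benzyloxy)-4-oxo-4H-chromene-8-carbaldehyde F10.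
   - Conjugate addition of 8 as in step 4 then leads to 11.

**Further compounds**

F1 | step 9 | (2S)-5,7-bis(benzyloxy)-2-[4-(benzyloxy)phenyl]-8-(4,4,5,5-tetramethyl-1,3,2-dioxaborolan-2-yl)chroman-4-one | O=C1C[C@@H](c2ccc(OCc3ccccc3)cc2)Oc2c(B3OC(C)(C)C(C)(C)O3)c(OCc3ccccc3)cc(OCc3ccccc3)c21
F2 | step 9 | luteolin | O=c1cc(-c2ccc(O)c(O)c2)oc2cc(O)cc(O)c12
F3 | step 9 | 5,7,3',4'-tetrakis(benzyloxy)flavone | O=c1cc(-c2ccc(OCc3ccccc3)c(OCc3ccccc3)c2)oc2cc(OCc3ccccc3)cc(OCc3ccccc3)c12
F4 | step 9 | 5,7-bis(benzyloxy)-2-[3,4-bis(benzyloxy)phenyl]-3-iodo-4H-chromen-4-one | O=c1c(I)c(-c2ccc(OCc3ccccc3)c(OCc3ccccc3)c2)oc2cc(OCc3ccccc3)cc(OCc3ccccc3)c12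
F5 | step 9 | 5,7-bis(benzyloxy)-2-[3,4-bis(benzyloxy)phenyl]-3-{(2S)-5,7-bis(benzyloxy)-2-[4-(benzyloxy)phenyl]-4-oxochroman-8-yl}-4H-chromen-4-one | O=C1C[C@@H](c2ccc(OCc3ccccc3)cc2)Oc2c(-c3c(-c4ccc(OCc5ccccc5)c(OCc5ccccc5)c4)oc4cc(OCc5ccccc5)cc(OCc5ccccc5)c4c3=O)c(OCc3ccccc3)cc(OCc3ccccc3)c21
F6 | step 9 | (2S,3S)-2-(3,4-dihydroxyphenyl)-5,7-dihydroxy-3-[(2S)-5,7-dihydroxy-2-(4-hydroxyphenyl)-4-oxochroman-8-yl]chroman-4-one | O=C1C[C@@H](c2ccc(O)cc2)Oc2c1c(O)cc(O)c2[C@@H]1C(=O)c2c(O)cc(O)cc2O[C@@H]1c1ccc(O)c(O)c1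
F7 | step 8 | {4,6-bis(benzyloxy)-2-[3,4-bis(benzyloxy)phenyl]benzofuran-3-yl}oxy(trimethyl)silane | C[Si](C)(C)Oc1c(-c2ccc(OCc3ccccc3)c(OCc3ccccc3)c2)oc2cc(OCc3ccccc3)cc(OCc3ccccc3)c12
F8 | step 8 | (2R)-epimer of 13 at the quaternary benzofuranone carbon | O=C1C[C@@H](c2ccc(OCc3ccccc3)cc2)Oc2c1c(OCc1ccccc1)cc(OCc1ccccc1)c2C(NS(=O)(=O)c1ccc(C)cc1)[C@@]1(c2ccc(OCc3ccccc3)c(OCc3ccccc3)c2)Oc2cc(OCc3ccccc3)cc(OCc3ccccc3)c2C1=O
F9 | step 5 | 3-acetyl-4,6-bis(benzyloxy)-2-hydroxybenzaldehyde | CC(=O)c1c(O)c(C=O)c(OCc2ccccc2)cc1OCc1ccccc1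
F10 | step 5 | 5,7-bis(benzyloxy)-4-oxo-4H-chromene-8-carbaldehyde | O=Cc1c(OCc2ccccc2)cc(OCc2ccccc2)c2c(=O)ccoc12
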